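**Plan**
- Cuts: O–H goes back to O–CH3. C3–Br and C4–Br go back to C–H, and C5–Br goes back to C5–CO2Et. The pyrrole bonds C2–C3 and C4–C5 are then cut together, and the C2=N1 imine bond last.
- Enabling feature: the pyrrole is numbered N1, C2 (carbon bearing the dibromophenol ring), C3, C4, C5. These locants are used in every Why line, while the systematic names of the esters and acids count from the carboxyl end. C2–N1–C5 has the connectivity of a 1,3-dipole built from an aryl aldehyde carbon and the N–CH2 of glycine. C3–C4 is a plain two-carbon unit that an ethene with one leaving group on each carbon can supply at the aromatic oxidation level.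
- Forward: the benzene ring is bought with both bromines in place, and O-methylation and imine formation prepare the dipole precursor. The pyrrole is the only ring built, and it closes in one flask by [3+2] cycloaddition and loss of two sulfinates.
- End game: saponification, threefold bromination (C3–H, C4–H, ipso at C5 with loss of CO2) and ether cleavage.
- Stereochemistry: the target has none. The four stereocentres of the cycloadduct are transient and are erased on aromatisation.

Key step: step 3

Assumption: the target SMILES carries no stereodescriptor and the aryl–pyrrole axis (flanked by OH/H and by NH/Br on a five-membered ring) is taken to rotate freely, so the compound is achiral and no enantiomer has to be selected.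

**Step 1**
Reactants: 1 3,5-dibromosalicylaldehyde
Product: 2 3,5-dibromo-2-methoxybenzaldehyde
Conditions: MeI (1.5 equiv), K2CO3 (2 equiv), DMF, rt
Reagents that add atoms: iodomethane, CI
Why: Williamson ether synthesis: carbonate fully ionises the phenol, which two bromines and the ortho formyl group make acidic, and the phenoxide should displace iodide from MeI by SN2, removing the acidic, metal-binding OH that would quench the dipole of step 3 while CHO and C–Br stay inert.

**Step 2**
Reactants: 2 3,5-dibromo-2-methoxybenzaldehyde; 3 glycine ethyl ester hydrochloride
Product: 4 ethyl (E)-N-(3,5-dibromo-2-methoxybenzylidene)glycinate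
Conditions: Et3N (1.1 equiv), MgSO4, CH2Cl2, rt; filtration, water wash, used crude
Reagents that add atoms: none
Why: Schiff-base condensation: the amine released by Et3N adds to the aldehyde and MgSO4 binds the water, so the equilibrium should lie with the aldimine, which takes the less strained E geometry and is carried on without chromatography because it hydrolyses on silica.

**Step 3**
Reactants: 4 ethyl (E)-N-(3,5-dibromo-2-methoxybenzylidene)glycinate; 5 (E)-1,2-bis(phenylsulfonyl)ethene
Product: 8 ethyl 5-(3,5-dibromo-2-methoxyphenyl)-1H-pyrrole-2-carboxylate, via bis-sulfonyl pyrrolidine 6 (not isolated), via sulfonyl dihydropyrrole 7 (not isolated)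
Conditions: AgOAc (10 mol %), PPh3 (10 mol %), Et3N (20 mol %), THF, rt, dark; then DBU (3 equiv), rt
Reagents that add atoms: none
Why: Silver(I) chelates the imine nitrogen and the ester carbonyl of 4, so that Et3N can remove a glycine CH2 proton and give the N-metalated azomethine ylide, a W-shaped 2-azaallyl anion with nucleophilic ends at the future C5 and C2. This dipole adds to the C=C of 5 and forms C4–C5 and C2–C3 in an intermolecular [3+2] ring closure to pyrrolidine 6, either concerted and asynchronous or as a Michael addition through C5 followed by a 5-endo-trig Mannich closure of the α-sulfonyl carbanion C3 onto the metal-activated C2=N1 bond. DBU then starts two E1cB eliminations: removal of the C5–H next to the ester expels the C4 sulfinate to give 7, and loss of the C3 sulfinate together with the benzylic C2–H leaves aromatic 8, so the oxidation level of the pyrrole comes from the two leaving groups and the aryl C–Br bonds never meet an oxidant or a cross-coupling metal. The closest known reaction type is the silver- or copper-catalysed 1,3-dipolar cycloaddition of α-iminoesters with 1,2-bis(sulfonyl)ethenes used as acetylene equivalents, followed by base-induced desulfonylative aromatisation. The four stereocentres of 6 follow from the ylide geometry (C2/C5 cis) and from suprafacial addition to the E-alkene (C3/C4 trans), arise in racemic form and are all destroyed in 8, so none needs control. The step needs only chemoselectivity (cycloaddition ahead of imine hydrolysis, ylide self-addition and amine attack on 5), which the strong electrophilicity conferred by two sulfonyl groups, dry solvent and the late addition of DBU should secure, and since the two alkene carbons of 5 are equivalent only one regioisomer is possible.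

**Step 4**
Reactants: 8 ethyl 5-(3,5-dibromo-2-methoxyphenyl)-1H-pyrrole-2-carboxylate
Product: 9 5-(3,5-dibromo-2-methoxyphenyl)-1H-pyrrole-2-carboxylic acid
Conditions: NaOH (5 equiv), EtOH–H2O, 70 °C; then 1 M HCl to pH 3, 0 °C
Reagents that add atoms: sodium hydroxide, [Na+].[OH-]
Why: Ester saponification (BAc2): excess hydroxide and heat make up for the low electrophilicity of a pyrrole-2-carboxylate, the aryl bromides and the methyl ether do not react with aqueous hydroxide at this temperature, and cold acidification to only pH 3 should avoid acid-induced protodecarboxylation.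

**Step 5**
Reactants: 9 5-(3,5-dibromo-2-methoxyphenyl)-1H-pyrrole-2-carboxylic acid
Product: 10 2,3,4-tribromo-5-(3,5-dibromo-2-methoxyphenyl)-1H-pyrrole
Conditions: NBS (3.05 equiv), LiOAc (20 mol %), DMF, 0 °C → rt, dark
Reagents that add atoms: N-bromosuccinimide, O=C1CCC(=O)N1Br
Why: Electrophilic pyrrole bromination combined with halodecarboxylation (Hunsdiecker-type ipso substitution, known for pyrrole-2-carboxylic acids): NBS should first substitute the free β-positions C3 and C4 and then attack the carboxylate-bearing C5, where the σ-complex rearomatises by losing CO2 with acetate as proton shuttle, while the anisole ring is safe because both positions ortho and the one para to OMe are occupied and two bromines deactivate it.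

**Step 6**
Reactants: 10 2,3,4-tribromo-5-(3,5-dibromo-2-methoxyphenyl)-1H-pyrrole
Product: 11 pentabromopseudilin, 2,4-dibromo-6-(3,4,5-tribromo-1H-pyrrol-2-yl)phenol
Conditions: BBr3 (3 equiv), CH2Cl2, −78 °C → rt; then H2O, 0 °C
Reagents that add atoms: none
Why: Lewis-acid cleavage of an aryl methyl ether: BBr3 binds the methoxy oxygen, which its two ortho neighbours twist out of conjugation, bromide removes the methyl group by SN2 and water hydrolyses the B–O bond to the phenol, conditions under which aryl and pyrrole C–Br bonds should persist.

**Compound list**
1 | 3,5-dibromosalicylaldehyde (3,5-dibromo-2-hydroxybenzaldehyde) | O=Cc1cc(Br)cc(Br)c1O | starting material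
2 | 3,5-dibromo-2-methoxybenzaldehyde | O=Cc1cc(Br)cc(Br)c1OC | intermediate
3 | glycine ethyl ester hydrochloride | Cl.NCC(=O)OCC | starting material
4 | ethyl (E)-N-(3,5-dibromo-2-methoxybenzylidene)glycinate | CCOC(=O)C/N=C/c1cc(Br)cc(Br)c1OC | intermediate
5 | (E)-1,2-bis(phenylsulfonyl)ethene | O=S(=O)(/C=C/S(=O)(=O)c1ccccc1)c1ccccc1 | starting material
6 | ethyl rel-(2S,3R,4R,5R)-5-(3,5-dibromo-2-methoxyphenyl)-3,4-bis(phenylsulfonyl)pyrrolidine-2-carboxylate; racemic, ester and aryl cis, sulfonyl groups trans, sulfonyl next to the aryl group trans to it; one enantiomer drawn | CCOC(=O)[C@@H]1N[C@H](c2cc(Br)cc(Br)c2OC)[C@@H](S(=O)(=O)c2ccccc2)[C@@H]1S(=O)(=O)c1ccccc1 | intermediate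
7 | ethyl rel-(4S,5R)-5-(3,5-dibromo-2-methoxyphenyl)-4-(phenylsulfonyl)-4,5-dihydro-1H-pyrrole-2-carboxylate; racemic, 4,5-trans; one enantiomer drawn | CCOC(=O)C1=C[C@H](S(=O)(=O)c2ccccc2)[C@@H](c2cc(Br)cc(Br)c2OC)N1 | intermediate
8 | ethyl 5-(3,5-dibromo-2-methoxyphenyl)-1H-pyrrole-2-carboxylate | CCOC(=O)c1ccc([nH]1)-c1cc(Br)cc(Br)c1OC | intermediate
9 | 5-(3,5-dibromo-2-methoxyphenyl)-1H-pyrrole-2-carboxylic acid | OC(=O)c1ccc([nH]1)-c1cc(Br)cc(Br)c1OC | intermediate
10 | 2,3,4-tribromo-5-(3,5-dibromo-2-methoxyphenyl)-1H-pyrrole (O-methyl ether of the target) | COc1c(Br)cc(Br)cc1-c1[nH]c(Br)c(Br)c1Br | intermediate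
11 | pentabromopseudilin, 2,4-dibromo-6-(3,4,5-tribromo-1H-pyrrol-2-yl)phenol | Oc1c(Br)cc(Br)cc1-c1[nH]c(Br)c(Br)c1Br | target

**Step count**
Total steps: 6. Longest linear sequence: 6 steps (1 → 2 → 4 → 8 → 9 → 10 → 11).

**Steps most likely to fail**

Step 5. Once two bromines have deactivated the ring, ipso attack at the carboxyl-bearing carbon may lag, and the remaining NBS may then oxidise the pyrrole instead of replacing the carboxyl group. The fallback separates decarboxylation from bromination.
- It sets out from 9, which is protodecarboxylated in trifluoroacetic acid at rt (ipso protonation of the electron-rich α-carbon, then loss of CO2). This gives 2-(3,5-dibromo-2-methoxyphenyl)-1H-pyrrole F1.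
- The three free pyrrole positions of F1 are then brominated with NBS (3 equiv) in THF from −78 °C to 0 °C.
- The route is rejoined at 10.

Step 3. The hindered ortho-substituted aryl imine may cycloadd slowly, so that amine addition to the disulfone and imine hydrolysis compete, or the elimination may stall after the first sulfinate has left. The fallback sets out from 4 and moves one of the two leaving groups from carbon to nitrogen.
- Silver-catalysed cycloaddition of 4 with phenyl vinyl sulfone, which is far less prone to amine addition, should give ethyl 5-(3,5-dibromo-2-methoxyphenyl)-4-(phenylsulfonyl)pyrrolidine-2-carboxylate F2. The sulfonyl group sits next to the aryl-bearing carbon.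
- NCS (1 equiv) converts the secondary amine into N-chloropyrrolidine F3.
- DBU removes HCl toward the more acidic ester-bearing carbon to give 1-pyrroline F4.
- The same base expels benzenesulfinate from F4 by E1cB, through the carbon next to the C=N bond. Tautomerisation then rejoins the route at 8.

Step 6. Acid released during ether cleavage and quench may protonate the electron-rich tribromopyrrole, causing loss or migration of the α-bromine and darkening of the material. The fallback changes the order of events and sets out from 8.
- The ether is cleaved with BBr3 while the pyrrole still carries the stabilising ester and no bromine. This gives ethyl 5-(3,5-dibromo-2-hydroxyphenyl)-1H-pyrrole-2-carboxylate F5.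
- Saponification gives 5-(3,5-dibromo-2-hydroxyphenyl)-1H-pyrrole-2-carboxylic acid F6.
- The threefold bromination with NBS and catalytic LiOAc is run last on F6, whose phenol ring has no free ortho or para position.
- The route is rejoined at 11.

**Further compounds**
F1 | step 5 | 2-(3,5-dibromo-2-methoxyphenyl)-1H-pyrrole | COc1c(Br)cc(Br)cc1-c1ccc[nH]1
F2 | step 3 | ethyl 5-(3,5-dibromo-2-methoxyphenyl)-4-(phenylsulfonyl)pyrrolidine-2-carboxylate (racemic, all-cis endo adduct, one enantiomer drawn) | CCOC(=O)[C@@H]1N[C@H](c2cc(Br)cc(Br)c2OC)[C@H](S(=O)(=O)c2ccccc2)C1
F3 | step 3 | ethyl 1-chloro-5-(3,5-dibromo-2-methoxyphenyl)-4-(phenylsulfonyl)pyrrolidine-2-carboxylate (racemic, all-cis, one enantiomer drawn) | CCOC(=O)[C@@H]1N(Cl)[C@H](c2cc(Br)cc(Br)c2OC)[C@H](S(=O)(=O)c2ccccc2)C1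
F4 | step 3 | ethyl 2-(3,5-dibromo-2-methoxyphenyl)-3-(phenylsulfonyl)-3,4-dihydro-2H-pyrrole-5-carboxylate (racemic, 2,3-cis, one enantiomer drawn) | CCOC(=O)C1=N[C@H](c2cc(Br)cc(Br)c2OC)[C@H](S(=O)(=O)c2ccccc2)C1
F5 | step 6 | ethyl 5-(3,5-dibromo-2-hydroxyphenyl)-1H-pyrrole-2-carboxylate | CCOC(=O)c1ccc([nH]1)-c1cc(Br)cc(Br)c1O
F6 | step 6 | 5-(3,5-dibromo-2-hydroxyphenyl)-1H-pyrrole-2-carboxylic acid | OC(=O)c1ccc([nH]1)-c1cc(Br)cc(Br)c1O
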